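**Plan**
The retrosynthesis first cuts the four O–benzyl bonds, then the apigenin pyranone at O1–C2 (cyclodehydration) and C2–C3 (Baker–Venkataraman acyl transfer). This leads back to a benzoic acid carried on the acacetin half and to dibenzylated phloroacetophenone.
The acacetin pyranone is cut at O1–C8a (enolate O-arylation), its diketone at C2–C3 (enolate acylation), the acetyl group at C4–C4a (Friedel–Crafts) and the diaryl ether at the O–C4' bond of the benzoate ring (SNAr).
Enabling feature: in ring A of the acacetin half, C4a is flanked by two oxygen-bearing carbons, C5 and C8a. With bromine at C8a and a benzyl ether on the C5 oxygen, only O1–C8a can form, and the C8a–Br bond lies ortho to the C4 carbonyl.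
Forward order: diaryl ether, acetyl and benzyl groups on ring A, 1,3-diketone, acacetin ring C, then ester hydrolysis, aryl ester, apigenin ring C and global debenzylation.
Stereochemistry: the target has no stereocentre, so none has to be set.

Key step: step 6

Remark: flavone numbering (O1, C2, C3, C4, C4a, C5 to C8, C8a) is used for each half; compounds 1, 2, 7 and 11 and all reagents are taken as commercial.

**Route**

Step 1
Reactants: 1 4-bromo-2,6-dimethoxyphenol; 2 methyl 4-fluorobenzoate
Product: 3 methyl 4-(4-bromo-2,6-dimethoxyphenoxy)benzoate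
Conditions: Cs2CO3, DMSO, 110 °C
Reagents that add atoms: none
Why: Nucleophilic aromatic substitution (SNAr), in which the caesium phenoxide adds para to the ester and fluoride leaves through a Meisenheimer intermediate, while the aryl bromide is inert without a metal catalyst.

Step 2
Reactants: 3 methyl 4-(4-bromo-2,6-dimethoxyphenoxy)benzoate
Product: 4 methyl 4-(3-acetyl-4-bromo-2,6-dimethoxyphenoxy)benzoate
Conditions: AcCl, AlCl3, CH2Cl2, 0 °C to rt
Reagents that add atoms: acetyl chloride, CC(=O)Cl
Why: Friedel–Crafts acylation, in which the two free positions of ring A are equivalent and each is ortho to one methoxy group and para to the other, whereas the ester-bearing ring is deactivated, so a single regioisomer should result.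

Step 3
Reactants: 4 methyl 4-(3-acetyl-4-bromo-2,6-dimethoxyphenoxy)benzoate
Product: 5 methyl 4-(3-acetyl-4-bromo-2,6-dihydroxyphenoxy)benzoate
Conditions: BBr3, CH2Cl2, −78 to 0 °C; then H2O
Reagents that add atoms: none
Why: Lewis-acid cleavage of aryl methyl ethers with BBr3, which at low temperature is faster than attack on a methyl ester and leaves the diaryl ether, ketone and aryl bromide untouched.

Step 4
Reactants: 5 methyl 4-(3-acetyl-4-bromo-2,6-dihydroxyphenoxy)benzoate
Product: 6 methyl 4-[3-acetyl-2,6-bis(benzyloxy)-4-bromophenoxy]benzoate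
Conditions: BnBr, K2CO3, DMF, 60 °C
Reagents that add atoms: benzyl bromide, BrCc1ccccc1
Why: Williamson etherification of both phenoxides, with carbonate too weak to enolise the methyl ketone and the twisted, doubly ortho-substituted acetyl group giving only a weak hydrogen bond to the neighbouring phenol.

Step 5
Reactants: 6 methyl 4-[3-acetyl-2,6-bis(benzyloxy)-4-bromophenoxy]benzoate; 7 4-methoxybenzoyl chloride
Product: 8 methyl 4-{2,6-bis(benzyloxy)-4-bromo-3-[3-(4-methoxyphenyl)-3-oxopropanoyl]phenoxy}benzoate
Conditions: LiN(SiMe3)2 (2.2 equiv), THF, −78 °C; then 7, −78 to 0 °C; aq. NH4Cl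
Reagents that add atoms: none
Why: Claisen-type C-acylation of the lithium enolate of a methyl ketone by an aroyl chloride, where the second equivalent of base takes up the more acidic 1,3-diketone and the acid chloride is far more electrophilic than the methyl benzoate.

Step 6
Reactants: 8 methyl 4-{2,6-bis(benzyloxy)-4-bromo-3-[3-(4-methoxyphenyl)-3-oxopropanoyl]phenoxy}benzoate
Product: 9 methyl 4-{[5,7-bis(benzyloxy)-2-(4-methoxyphenyl)-4-oxo-4H-chromen-6-yl]oxy}benzoate
Conditions: CuI (10 mol%), 1,10-phenanthroline (20 mol%), K2CO3, DMF, 110 °C, N2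
Reagents that add atoms: none
Why: K2CO3 converts the 1,3-diketone into its potassium enolate, which binds CuI as a β-diketonate; monovalent copper inserts into the C8a–Br bond ortho to the C4 carbonyl, and the resulting trivalent copper aryl enolate undergoes C–O reductive elimination to form O1–C8a. The closest known reaction type is the copper-catalysed intramolecular Ullmann-type O-arylation of 1-(2-haloaryl)-1,3-diketones to flavones, whose base-only counterpart is an addition–elimination through a Meisenheimer-type enolate. Ring C closes as a six-membered ring by reductive elimination from a seven-membered copper chelate, which in the uncatalysed pathway corresponds to a 6-endo-trig attack of the distal enol oxygen on C8a of the C4a=C8a bond conjugated with the C4 carbonyl. No stereocentre is formed. The step needs O- over C-arylation and a single regiochemical outcome: attack by the central carbon or by the proximal carbonyl oxygen would have to form a four-membered ring, so only the distal oxygen can reach C8a, and since C8a carries the only halogen while the C5 oxygen is capped as a benzyl ether, the 5,6,7-trioxygenated pattern with the aryloxy group at C6 follows without ambiguity. The methyl ester, the benzyl ethers and the diaryl ether should be inert to carbonate and copper under these conditions.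

Step 7
Reactants: 9 methyl 4-{[5,7-bis(benzyloxy)-2-(4-methoxyphenyl)-4-oxo-4H-chromen-6-yl]oxy}benzoate
Product: 10 4-{[5,7-bis(benzyloxy)-2-(4-methoxyphenyl)-4-oxo-4H-chromen-6-yl]oxy}benzoic acid
Conditions: LiOH·H2O, THF/MeOH/H2O, rt to 40 °C; then 1 M HCl
Reagents that add atoms: lithium hydroxide, [Li+].[OH-]
Why: Saponification of a methyl benzoate by acyl–oxygen cleavage, under conditions mild enough that the pyranone ring of the flavone should not be opened.

Step 8
Reactants: 11 2,4,6-trihydroxyacetophenone
Product: 12 1-[2,4-bis(benzyloxy)-6-hydroxyphenyl]ethan-1-one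
Conditions: BnBr (2.1 equiv), K2CO3, DMF, rt
Reagents that add atoms: benzyl bromide, BrCc1ccccc1
Why: Selective Williamson etherification, in which the para hydroxyl and one ortho hydroxyl are alkylated and the remaining ortho hydroxyl is held back by its strong hydrogen bond to the acetyl carbonyl.

Step 9
Reactants: 10 4-{[5,7-bis(benzyloxy)-2-(4-methoxyphenyl)-4-oxo-4H-chromen-6-yl]oxy}benzoic acid; 12 1-[2,4-bis(benzyloxy)-6-hydroxyphenyl]ethan-1-one
Product: 13 2-acetyl-3,5-bis(benzyloxy)phenyl 4-{[5,7-bis(benzyloxy)-2-(4-methoxyphenyl)-4-oxo-4H-chromen-6-yl]oxy}benzoate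
Conditions: DCC, DMAP (cat.), CH2Cl2, rt
Reagents that add atoms: none
Why: Steglich esterification, in which the acylpyridinium formed from the carbodiimide-activated acid transfers the aroyl group to the hydrogen-bonded phenol, the usual entry to a Baker–Venkataraman flavone synthesis.

Step 10
Reactants: 13 2-acetyl-3,5-bis(benzyloxy)phenyl 4-{[5,7-bis(benzyloxy)-2-(4-methoxyphenyl)-4-oxo-4H-chromen-6-yl]oxy}benzoate
Product: 15 5,7-bis(benzyloxy)-6-{4-[5,7-bis(benzyloxy)-4-oxo-4H-chromen-2-yl]phenoxy}-2-(4-methoxyphenyl)-4H-chromen-4-one, via Baker–Venkataraman diketone 14 (not isolated)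
Conditions: KOt-Bu, THF, 0 °C to rt; AcOH quench, evaporate; then p-TsOH·H2O (cat.), toluene, 90 °C
Reagents that add atoms: none
Why: Baker–Venkataraman rearrangement (intramolecular Claisen transfer of the aroyl group from oxygen to the acetyl enolate carbon through a six-membered transition state) followed by acid-catalysed cyclodehydration of the 2-hydroxyaryl 1,3-diketone, which closes ring C of the apigenin half; any early loss of the acid-labile 5-O-benzyl group would be harmless because the next step removes all four.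

Step 11
Reactants: 15 5,7-bis(benzyloxy)-6-{4-[5,7-bis(benzyloxy)-4-oxo-4H-chromen-2-yl]phenoxy}-2-(4-methoxyphenyl)-4H-chromen-4-one
Product: 16 cryptomerin A, 6-[4-(5,7-dihydroxy-4-oxo-4H-chromen-2-yl)phenoxy]-5,7-dihydroxy-2-(4-methoxyphenyl)-4H-chromen-4-one
Conditions: H2 (1 atm), Pd/C (10 wt%), THF/MeOH, rt
Reagents that add atoms: none
Why: Catalytic hydrogenolysis of the four benzylic C–O bonds, which at ambient pressure should leave the aryl methyl ether, the diaryl ether and the conjugated C2=C3 bonds of both pyranones intact.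

**Compound list**
1 | 4-bromo-2,6-dimethoxyphenol | COc1cc(Br)cc(OC)c1O | starting material
2 | methyl 4-fluorobenzoate | COC(=O)c1ccc(F)cc1 | starting material
3 | methyl 4-(4-bromo-2,6-dimethoxyphenoxy)benzoate | COC(=O)c1ccc(Oc2c(OC)cc(Br)cc2OC)cc1 | intermediate
4 | methyl 4-(3-acetyl-4-bromo-2,6-dimethoxyphenoxy)benzoate | COC(=O)c1ccc(Oc2c(OC)cc(Br)c(C(C)=O)c2OC)cc1 | intermediate
5 | methyl 4-(3-acetyl-4-bromo-2,6-dihydroxyphenoxy)benzoate | COC(=O)c1ccc(Oc2c(O)cc(Br)c(C(C)=O)c2O)cc1 | intermediate
6 | methyl 4-[3-acetyl-2,6-bis(benzyloxy)-4-bromophenoxy]benzoate | COC(=O)c1ccc(Oc2c(OCc3ccccc3)cc(Br)c(C(C)=O)c2OCc2ccccc2)cc1 | intermediate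
7 | 4-methoxybenzoyl chloride | COc1ccc(C(=O)Cl)cc1 | starting material
8 | methyl 4-{2,6-bis(benzyloxy)-4-bromo-3-[3-(4-methoxyphenyl)-3-oxopropanoyl]phenoxy}benzoate | COC(=O)c1ccc(Oc2c(OCc3ccccc3)cc(Br)c(C(=O)CC(=O)c3ccc(OC)cc3)c2OCc2ccccc2)cc1 | intermediate
9 | methyl 4-{[5,7-bis(benzyloxy)-2-(4-methoxyphenyl)-4-oxo-4H-chromen-6-yl]oxy}benzoate | COC(=O)c1ccc(Oc2c(OCc3ccccc3)cc3oc(-c4ccc(OC)cc4)cc(=O)c3c2OCc2ccccc2)cc1 | intermediate
10 | 4-{[5,7-bis(benzyloxy)-2-(4-methoxyphenyl)-4-oxo-4H-chromen-6-yl]oxy}benzoic acid | OC(=O)c1ccc(Oc2c(OCc3ccccc3)cc3oc(-c4ccc(OC)cc4)cc(=O)c3c2OCc2ccccc2)cc1 | intermediate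
11 | 2,4,6-trihydroxyacetophenone | CC(=O)c1c(O)cc(O)cc1O | starting material
12 | 1-[2,4-bis(benzyloxy)-6-hydroxyphenyl]ethan-1-one | CC(=O)c1c(O)cc(OCc2ccccc2)cc1OCc1ccccc1 | intermediate
13 | 2-acetyl-3,5-bis(benzyloxy)phenyl 4-{[5,7-bis(benzyloxy)-2-(4-methoxyphenyl)-4-oxo-4H-chromen-6-yl]oxy}benzoate | CC(=O)c1c(OC(=O)c2ccc(Oc3c(OCc4ccccc4)cc4oc(-c5ccc(OC)cc5)cc(=O)c4c3OCc3ccccc3)cc2)cc(OCc2ccccc2)cc1OCc1ccccc1 | intermediate
14 | 1-[2,4-bis(benzyloxy)-6-hydroxyphenyl]-3-(4-{[5,7-bis(benzyloxy)-2-(4-methoxyphenyl)-4-oxo-4H-chromen-6-yl]oxy}phenyl)propane-1,3-dione | O=C(CC(=O)c1ccc(Oc2c(OCc3ccccc3)cc3oc(-c4ccc(OC)cc4)cc(=O)c3c2OCc2ccccc2)cc1)c1c(O)cc(OCc2ccccc2)cc1OCc1ccccc1 | intermediate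
15 | 5,7-bis(benzyloxy)-6-{4-[5,7-bis(benzyloxy)-4-oxo-4H-chromen-2-yl]phenoxy}-2-(4-methoxyphenyl)-4H-chromen-4-one | COc1ccc(-c2cc(=O)c3c(OCc4ccccc4)c(Oc4ccc(-c5cc(=O)c6c(OCc7ccccc7)cc(OCc7ccccc7)cc6o5)cc4)c(OCc4ccccc4)cc3o2)cc1 | intermediate
16 | cryptomerin A | COc1ccc(-c2cc(=O)c3c(O)c(Oc4ccc(-c5cc(=O)c6c(O)cc(O)cc6o5)cc4)c(O)cc3o2)cc1 | target

**Step count and risks**
Total steps: 11. Longest linear sequence: 10 (steps 1 to 7 and 9 to 11, from compound 1).

Steps most likely to fail:

Step 6. Oxidative addition into the electron-rich, ortho-acylated C–Br bond may be slow, so that protodebromination or retro-Claisen cleavage of the diketone by carbonate competes with ring closure. The fallback closes ring C at O1–C2 instead and sets out from compound 6. Miyaura borylation (B2pin2, PdCl2(dppf), KOAc, dioxane, 90 °C) should give methyl 4-[3-acetyl-2,6-bis(benzyloxy)-4-(4,4,5,5-tetramethyl-1,3,2-dioxaborolan-2-yl)phenoxy]benzoate F1. Oxidation with NaBO3·4H2O in THF/H2O should give methyl 4-[3-acetyl-2,6-bis(benzyloxy)-4-hydroxyphenoxy]benzoate F2. Claisen–Schmidt condensation with 4-methoxybenzaldehyde (KOH, EtOH/THF, rt), with saponification of the ester in the same pot, should give 4-{2,6-bis(benzyloxy)-4-hydroxy-3-[(2E)-3-(4-methoxyphenyl)prop-2-enoyl]phenoxy}benzoic acid F3. Oxidative cyclisation of this 2'-hydroxychalcone with catalytic I2 in DMSO at 120 °C returns to the route at compound 10, bypassing 8 and 9. Regiochemistry stays unambiguous because the only free phenol is the one put in place of bromine.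

Step 2. Acylation at the crowded site between bromine and a methoxy group may stall, while the Lewis acid demethylates the ether or attacks the ester instead. The fallback sets out from compound 3 and uses a smaller electrophile. Rieche formylation (Cl2CHOMe, TiCl4, CH2Cl2, 0 °C) should give methyl 4-(4-bromo-3-formyl-2,6-dimethoxyphenoxy)benzoate F4. Addition of MeMgBr in THF at −78 °C, where the aldehyde reacts far faster than the benzoate ester, should give racemic methyl 4-[4-bromo-3-(1-hydroxyethyl)-2,6-dimethoxyphenoxy]benzoate F5. Dess–Martin oxidation in CH2Cl2 returns to the route at compound 4.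

Step 1. Attack of the doubly ortho-substituted phenoxide on the only moderately activated fluoroarene may be sluggish, and at the temperature needed the phenoxide may O-demethylate the ester. The fallback sets out from compound 1 and forms the same C–O bond by oxidative copper coupling rather than SNAr. Chan–Lam–Evans coupling with [4-(methoxycarbonyl)phenyl]boronic acid (Cu(OAc)2, pyridine, 4 Å molecular sieves, CH2Cl2, air, rt) comes back to the route directly at compound 3 and makes no new compound (F0).

**Further compounds**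
F1 | step 6 | methyl 4-[3-acetyl-2,6-bis(benzyloxy)-4-(4,4,5,5-tetramethyl-1,3,2-dioxaborolan-2-yl)phenoxy]benzoate | COC(=O)c1ccc(Oc2c(OCc3ccccc3)cc(B3OC(C)(C)C(C)(C)O3)c(C(C)=O)c2OCc2ccccc2)cc1
F2 | step 6 | methyl 4-[3-acetyl-2,6-bis(benzyloxy)-4-hydroxyphenoxy]benzoate | COC(=O)c1ccc(Oc2c(OCc3ccccc3)cc(O)c(C(C)=O)c2OCc2ccccc2)cc1
F3 | step 6 | 4-{2,6-bis(benzyloxy)-4-hydroxy-3-[(2E)-3-(4-methoxyphenyl)prop-2-enoyl]phenoxy}benzoic acid | OC(=O)c1ccc(Oc2c(OCc3ccccc3)cc(O)c(C(=O)/C=C/c3ccc(OC)cc3)c2OCc2ccccc2)cc1
F4 | step 2 | methyl 4-(4-bromo-3-formyl-2,6-dimethoxyphenoxy)benzoate | COC(=O)c1ccc(Oc2c(OC)cc(Br)c(C=O)c2OC)cc1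
F5 | step 2 | methyl 4-[4-bromo-3-(1-hydroxyethyl)-2,6-dimethoxyphenoxy]benzoate (racemic) | COC(=O)c1ccc(Oc2c(OC)cc(Br)c(C(C)O)c2OC)cc1
F0 | step 1 | none | none
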